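**Plan**

Numbering used: lactone O1, C2 (C=O), C3 (C–OH), C4 (C–aryl), C5 (stereocentre), C6 = the benzylic CH2 on C5.
Retrosynthesis: an extra bond C4–C6 is first added (a 2-oxabicyclo[3.1.0]hexane-3,4-dione); then C4–C5 and C4–C6 are cut together (carbene + alkene), then O1–C5 (acid + alkyne), then aryl–alkyne and aryl–prenyl.
Enabling feature: C5 carries O1 and C6, so C5–C6 is the reduced form of an enol-ester C=C; C4 lies between an aryl ring and the C3 carbonyl, so it can be a donor/acceptor carbene carbon, and the C3 ketone later serves as the radical acceptor that cuts C4–C6.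
Forward: prenylated aryl alkyne + silylated 4-hydroxyphenylpyruvic acid → Z enol ester (O1–C5) → diazo group at C4 → one event closes the butenolide ring (C4–C5) and a cyclopropane (C4–C6) → radical opening of C4–C6 leaves C6 as CH2 and C3 as the enol → desilylation.
Stereochemistry: C5 is set in the cyclopropanation by the chiral dirhodium catalyst (face of the enol-ester alkene); the two other stereocentres of the bicycle (C4, C6) are erased in the ring opening, and no later step touches C5.

Key step: step 7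

Assumption: the sense of induction of the dirhodium catalyst for this tether cannot be derived with certainty; the catalyst enantiomer used is the one leading to (1R)-13.

**Step 1**
Reactants: 1 4-iodophenol; 2 prenyl bromide (1-bromo-3-methylbut-2-ene)
Product: 3 4-iodo-2-(3-methylbut-2-en-1-yl)phenol
Conditions: NaH (1.0 equiv), toluene, 0 °C; then 2, rt
Reagents that add atoms: none
Why: ortho C-allylation of a sodium phenoxide as a tight ion pair in a non-polar solvent should place the prenyl group on the free ortho carbon (para is blocked by iodine), with the O-prenyl ether as the separable by-product.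

**Step 2**
Reactants: 3 4-iodo-2-(3-methylbut-2-en-1-yl)phenol
Product: 4 [4-iodo-2-(3-methylbut-2-en-1-yl)phenoxy]triisopropylsilane
Conditions: TIPSCl, imidazole, DMF, rt
Reagents that add atoms: triisopropylsilyl chloride, CC(C)[Si](Cl)(C(C)C)C(C)C
Why: standard phenol silylation; the bulky aryl silyl ether should survive the organometallic, acidic, carbene and radical steps and fall to fluoride at the end.

**Step 3**
Reactants: 4 [4-iodo-2-(3-methylbut-2-en-1-yl)phenoxy]triisopropylsilane; 5 ethynylmagnesium bromide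
Product: 6 [4-ethynyl-2-(3-methylbut-2-en-1-yl)phenoxy]triisopropylsilane
Conditions: 5, ZnBr2, THF, 0 °C; then 4, Pd(PPh3)4 (5 mol%), rt
Reagents that add atoms: none
Why: Negishi coupling of an aryl iodide with ethynylzinc bromide should give the terminal arylacetylene directly, without a C-silyl group to remove.

**Step 4**
Reactants: 7 4-hydroxyphenylpyruvic acid
Product: 9 (Z)-2-(triisopropylsilyloxy)-3-[4-(triisopropylsilyloxy)phenyl]prop-2-enoic acid, via tris-silyl derivative 8 (not isolated)
Conditions: TIPSOTf (3.3 equiv), Et3N, CH2Cl2, 0 °C; then THF/H2O/AcOH, rt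
Reagents that add atoms: triisopropylsilyl trifluoromethanesulfonate, CC(C)[Si](OS(=O)(=O)C(F)(F)F)(C(C)C)C(C)C
Why: exhaustive O-silylation of the enolised keto acid (phenol, Z enol and carboxyl oxygens) followed by selective hydrolysis of the silyl ester, the most labile Si–O bond, should leave an acid with no free enol OH and no acidic CH2.

**Step 5**
Reactants: 6 [4-ethynyl-2-(3-methylbut-2-en-1-yl)phenoxy]triisopropylsilane; 9 (Z)-2-(triisopropylsilyloxy)-3-[4-(triisopropylsilyloxy)phenyl]prop-2-enoic acid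
Product: 11 (Z)-2-[3-(3-methylbut-2-en-1-yl)-4-(triisopropylsilyloxy)phenyl]ethenyl 2-oxo-3-[4-(triisopropylsilyloxy)phenyl]propanoate, via silyl enol ether ester 10 (not isolated)
Conditions: [Ru(η3-2-methylallyl)2(dppb)] (2 mol%; dppb = Ph2P(CH2)4PPh2), toluene, 65 °C; then THF/2 M aq. HCl, rt
Reagents that add atoms: none
Why: ruthenium-catalysed anti-Markovnikov addition of a carboxylic acid to a terminal alkyne (carboxylate attack on a ruthenium vinylidene) should give the Z enol ester, after which acid hydrolysis of the silyl enol ether by C-protonation, a path closed to the two aryl silyl ethers, frees the arylpyruvate (largely enolised).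

**Step 6**
Reactants: 11 (Z)-2-[3-(3-methylbut-2-en-1-yl)-4-(triisopropylsilyloxy)phenyl]ethenyl 2-oxo-3-[4-(triisopropylsilyloxy)phenyl]propanoate
Product: 12 (Z)-2-[3-(3-methylbut-2-en-1-yl)-4-(triisopropylsilyloxy)phenyl]ethenyl 3-diazo-2-oxo-3-[4-(triisopropylsilyloxy)phenyl]propanoate
Conditions: p-ABSA (1.2 equiv), Et3N, MeCN, 0 °C to rt
Reagents that add atoms: 4-acetamidobenzenesulfonyl azide, CC(=O)Nc1ccc(cc1)S(=O)(=O)N=[N+]=[N-]
Why: Regitz diazo transfer to the benzylic CH2 activated by the C3 ketone should need only triethylamine, which spares the acyl-donor vinyl ester from stronger amidine bases.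

**Step 7**
Reactants: 12 (Z)-2-[3-(3-methylbut-2-en-1-yl)-4-(triisopropylsilyloxy)phenyl]ethenyl 3-diazo-2-oxo-3-[4-(triisopropylsilyloxy)phenyl]propanoate
Product: 13 (1R,5R,6R)-6-[3-(3-methylbut-2-en-1-yl)-4-(triisopropylsilyloxy)phenyl]-5-[4-(triisopropylsilyloxy)phenyl]-2-oxabicyclo[3.1.0]hexane-3,4-dione
Conditions: Rh2(PTAD)4 (1 mol%, of the handedness that delivers (1R)-13; PTAD = 2-(1-adamantyl)-2-phthalimidoacetate), PhCF3, 0 °C to rt, slow addition of 12 (final 0.01 M); filtered through neutral alumina and used at once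
Reagents that add atoms: none
Why: The dirhodium tetracarboxylate expels N2 from the aryl diazoketone, and the electrophilic donor/acceptor rhodium carbene at C4 adds to the tethered enol-ester C5=C6 in an asynchronous [2+1] event in which the C4–C5 bond forms first and the C4–C6 bond follows as positive charge builds up at benzylic C6. The closest known reaction type is the enantioselective dirhodium-catalysed intramolecular cyclopropanation of alkenyl diazo esters and diazoketones (allyl diazoacetates to 3-oxabicyclo[3.1.0]hexan-2-ones), together with the intermolecular cyclopropanation of styrenes and vinyl esters by aryl diazoketone carbenes. The lactone ring closes in the 5-exo mode through the three-atom tether C3–C2–O1 onto the proximal alkene carbon C5, and the three-membered ring by 3-exo collapse of C4 onto C6. C5 is set by the chiral carboxylate pocket of the catalyst, which selects the alkene face; C4 follows from the obligatory cis fusion and C6 from stereospecific syn addition to the Z alkene (aryl endo), and both are erased in step 8. The step needs chemoselectivity for the enol-ester double bond over the prenyl double bond, the arenes and C–H bonds: the tether allows only the five-membered closure, no sp3 C–H lies within reach of C4, and closure through the ketone oxygen to a dihydrofuran would demand a bridgehead double bond in a bicyclo[2.2.1] frame.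

**Step 8**
Reactants: 13 (1R,5R,6R)-6-[3-(3-methylbut-2-en-1-yl)-4-(triisopropylsilyloxy)phenyl]-5-[4-(triisopropylsilyloxy)phenyl]-2-oxabicyclo[3.1.0]hexane-3,4-dione
Product: 15 (5R)-3-hydroxy-5-{[3-(3-methylbut-2-en-1-yl)-4-(triisopropylsilyloxy)phenyl]methyl}-4-[4-(triisopropylsilyloxy)phenyl]furan-2(5H)-one, via stannyl enol ether 14 (not isolated)
Conditions: Bu3SnH (1.3 equiv), Et3B (0.2 equiv), air, toluene, 0 °C to rt; then aq. KF
Reagents that add atoms: none
Why: radical-chain reductive opening of a cyclopropyl ketone, in which the stannyl radical adds to the C3 ketone oxygen, the resulting radical cleaves the exocyclic C4–C6 bond (best overlap with the carbonyl π system, benzylic radical formed) and the C6 radical takes hydrogen from the stannane, so that no carbanion arises next to the C5–O1 bond, C5 is untouched and the tin enolate hydrolyses to the C3 enol.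

**Step 9**
Reactants: 15 (5R)-3-hydroxy-5-{[3-(3-methylbut-2-en-1-yl)-4-(triisopropylsilyloxy)phenyl]methyl}-4-[4-(triisopropylsilyloxy)phenyl]furan-2(5H)-one
Product: 16 (5R)-3-hydroxy-4-(4-hydroxyphenyl)-5-{[4-hydroxy-3-(3-methylbut-2-en-1-yl)phenyl]methyl}furan-2(5H)-one
Conditions: TBAF (2.2 equiv), AcOH (2.2 equiv), THF, 0 °C
Reagents that add atoms: none
Why: fluoride cleavage of the two aryl silyl ethers under acetic acid buffering should avoid both base-mediated loss of the C5 proton and acid-mediated cyclisation of the ortho-prenyl phenol to a chroman.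

**Compound list**

1 | 4-iodophenol | Oc1ccc(I)cc1 | starting material
2 | prenyl bromide (1-bromo-3-methylbut-2-ene) | CC(C)=CCBr | starting material
3 | 4-iodo-2-(3-methylbut-2-en-1-yl)phenol | CC(C)=CCc1cc(I)ccc1O | intermediate
4 | [4-iodo-2-(3-methylbut-2-en-1-yl)phenoxy]triisopropylsilane | CC(C)=CCc1cc(I)ccc1O[Si](C(C)C)(C(C)C)C(C)C | intermediate
5 | ethynylmagnesium bromide | C#C[Mg]Br | starting material
6 | [4-ethynyl-2-(3-methylbut-2-en-1-yl)phenoxy]triisopropylsilane | CC(C)=CCc1cc(C#C)ccc1O[Si](C(C)C)(C(C)C)C(C)C | intermediate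
7 | 4-hydroxyphenylpyruvic acid (drawn as keto form) | O=C(O)C(=O)Cc1ccc(O)cc1 | starting material
8 | triisopropylsilyl (Z)-2-(triisopropylsilyloxy)-3-[4-(triisopropylsilyloxy)phenyl]prop-2-enoate | CC(C)[Si](C(C)C)(C(C)C)OC(=O)/C(O[Si](C(C)C)(C(C)C)C(C)C)=C/c1ccc(O[Si](C(C)C)(C(C)C)C(C)C)cc1 | intermediate
9 | (Z)-2-(triisopropylsilyloxy)-3-[4-(triisopropylsilyloxy)phenyl]prop-2-enoic acid | OC(=O)/C(O[Si](C(C)C)(C(C)C)C(C)C)=C/c1ccc(O[Si](C(C)C)(C(C)C)C(C)C)cc1 | intermediate
10 | (Z)-2-[3-(3-methylbut-2-en-1-yl)-4-(triisopropylsilyloxy)phenyl]ethenyl (Z)-2-(triisopropylsilyloxy)-3-[4-(triisopropylsilyloxy)phenyl]prop-2-enoate | CC(C)=CCc1cc(/C=C\OC(=O)/C(O[Si](C(C)C)(C(C)C)C(C)C)=C/c2ccc(O[Si](C(C)C)(C(C)C)C(C)C)cc2)ccc1O[Si](C(C)C)(C(C)C)C(C)C | intermediate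
11 | (Z)-2-[3-(3-methylbut-2-en-1-yl)-4-(triisopropylsilyloxy)phenyl]ethenyl 2-oxo-3-[4-(triisopropylsilyloxy)phenyl]propanoate (drawn as keto form) | CC(C)=CCc1cc(/C=C\OC(=O)C(=O)Cc2ccc(O[Si](C(C)C)(C(C)C)C(C)C)cc2)ccc1O[Si](C(C)C)(C(C)C)C(C)C | intermediate
12 | (Z)-2-[3-(3-methylbut-2-en-1-yl)-4-(triisopropylsilyloxy)phenyl]ethenyl 3-diazo-2-oxo-3-[4-(triisopropylsilyloxy)phenyl]propanoate | CC(C)=CCc1cc(/C=C\OC(=O)C(=O)C(=[N+]=[N-])c2ccc(O[Si](C(C)C)(C(C)C)C(C)C)cc2)ccc1O[Si](C(C)C)(C(C)C)C(C)C | intermediate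
13 | (1R,5R,6R)-6-[3-(3-methylbut-2-en-1-yl)-4-(triisopropylsilyloxy)phenyl]-5-[4-(triisopropylsilyloxy)phenyl]-2-oxabicyclo[3.1.0]hexane-3,4-dione | CC(C)=CCc1cc([C@H]3[C@H]4OC(=O)C(=O)[C@@]34c2ccc(O[Si](C(C)C)(C(C)C)C(C)C)cc2)ccc1O[Si](C(C)C)(C(C)C)C(C)C | intermediate
14 | (5R)-5-{[3-(3-methylbut-2-en-1-yl)-4-(triisopropylsilyloxy)phenyl]methyl}-3-(tributylstannyloxy)-4-[4-(triisopropylsilyloxy)phenyl]furan-2(5H)-one | CC(C)=CCc1cc(C[C@H]2OC(=O)C(O[Sn](CCCC)(CCCC)CCCC)=C2c2ccc(O[Si](C(C)C)(C(C)C)C(C)C)cc2)ccc1O[Si](C(C)C)(C(C)C)C(C)C | intermediate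
15 | (5R)-3-hydroxy-5-{[3-(3-methylbut-2-en-1-yl)-4-(triisopropylsilyloxy)phenyl]methyl}-4-[4-(triisopropylsilyloxy)phenyl]furan-2(5H)-one | CC(C)=CCc1cc(C[C@H]2OC(=O)C(O)=C2c2ccc(O[Si](C(C)C)(C(C)C)C(C)C)cc2)ccc1O[Si](C(C)C)(C(C)C)C(C)C | intermediate
16 | (5R)-3-hydroxy-4-(4-hydroxyphenyl)-5-{[4-hydroxy-3-(3-methylbut-2-en-1-yl)phenyl]methyl}furan-2(5H)-one | CC(C)=CCc1cc(C[C@H]2OC(=O)C(O)=C2c2ccc(O)cc2)ccc1O | target

**Totals**

Total step count: 9. Longest linear sequence: 8 (steps 1, 2, 3, 5, 6, 7, 8, 9).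

**Steps most likely to fail**

Step 7. What may go wrong: poor facial selectivity of the carbene addition, or ionisation of the push–pull cyclopropane (donor aryl on C6, acceptor ketone on C4) that destroys the C5 configuration. Fallback, setting out from 12 and coming back at 15: decomposition of 12 with achiral Rh2(OAc)4 should give the racemic bicycle rac-(1R*,5R*,6R*)-6-[3-(3-methylbut-2-en-1-yl)-4-(triisopropylsilyloxy)phenyl]-5-[4-(triisopropylsilyloxy)phenyl]-2-oxabicyclo[3.1.0]hexane-3,4-dione F1. Catalytic Sc(OTf)3 in CH2Cl2 should then open the C4–C6 bond heterolytically, and loss of the C5 proton should give the achiral (5Z)-3-hydroxy-5-{[3-(3-methylbut-2-en-1-yl)-4-(triisopropylsilyloxy)phenyl]methylidene}-4-[4-(triisopropylsilyloxy)phenyl]furan-2(5H)-one F2. Asymmetric hydrogenation of the exocyclic enol-lactone C5=C6 bond of F2 with Ru(OAc)2(BINAP) (the enantiomer that leads to 5R) and H2 in MeOH should set C5 and give 15; the unfunctionalised prenyl alkene and the tetrasubstituted C3=C4 bond should not be reduced.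

Step 5. What may go wrong: slow addition of the hindered silyloxyacrylic acid to the alkyne with competing alkyne dimerisation or silyl migration, or hydrolytic loss of the activated vinyl ester during the aqueous acid unmasking.

Step 8. What may go wrong: slow hydrogen transfer to the stabilised C6 benzylic radical, so that the chain breaks down or a 1,2-acyloxy shift moves O1 from C5 to C6. Fallback, setting out from 13 and coming back at 15: an ionic instead of a radical opening, with Et3SiH (3 equiv) and Sc(OTf)3 (10 mol%) in CH2Cl2 at −40 °C. The Lewis acid should open the C4–C6 bond to the C6 benzylic cation and the C3 enolate, hydride should be delivered to C6, and the enolate should be silylated to (5R)-5-{[3-(3-methylbut-2-en-1-yl)-4-(triisopropylsilyloxy)phenyl]methyl}-3-(triethylsilyloxy)-4-[4-(triisopropylsilyloxy)phenyl]furan-2(5H)-one F3, which aqueous work-up should hydrolyse to 15.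

**Further compounds**

F1 | step 7 | rac-(1R*,5R*,6R*)-6-[3-(3-methylbut-2-en-1-yl)-4-(triisopropylsilyloxy)phenyl]-5-[4-(triisopropylsilyloxy)phenyl]-2-oxabicyclo[3.1.0]hexane-3,4-dione (racemate) | CC(C)=CCc1cc(C3C4OC(=O)C(=O)C34c2ccc(O[Si](C(C)C)(C(C)C)C(C)C)cc2)ccc1O[Si](C(C)C)(C(C)C)C(C)C
F2 | step 7 | (5Z)-3-hydroxy-5-{[3-(3-methylbut-2-en-1-yl)-4-(triisopropylsilyloxy)phenyl]methylidene}-4-[4-(triisopropylsilyloxy)phenyl]furan-2(5H)-one | CC(C)=CCc1cc(/C=C2\OC(=O)C(O)=C2c2ccc(O[Si](C(C)C)(C(C)C)C(C)C)cc2)ccc1O[Si](C(C)C)(C(C)C)C(C)C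
F3 | step 8 | (5R)-5-{[3-(3-methylbut-2-en-1-yl)-4-(triisopropylsilyloxy)phenyl]methyl}-3-(triethylsilyloxy)-4-[4-(triisopropylsilyloxy)phenyl]furan-2(5H)-one | CC(C)=CCc1cc(C[C@H]2OC(=O)C(O[Si](CC)(CC)CC)=C2c2ccc(O[Si](C(C)C)(C(C)C)C(C)C)cc2)ccc1O[Si](C(C)C)(C(C)C)C(C)C
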